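**Retrosynthetic overview** (germacrane numbering C1–C15 is used in the comments)
1. Target ⇐ epoxidation of the 1(10)-alkene ⇐ C8 esterification with epoxyangelic acid 27 ⇐ PMB removal; the C3 ester is installed earlier.
2. γ-Lactone ⇐ 1,2-reduction of the C6 ketone in cyclodecadienone 20 and lactonisation onto the C7 acrylate ester.
3. Ten-membered ring ⇐ ring-expanding Grob fragmentation of cis-decalin 17: the C1–C6 bond breaks, N2 (from a tertiary nitro group) leaves, the 1(10)E alkene is formed and the 4Z alkene is carried over from the cyclohexene.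
4. Decalin ⇐ ring A from 1,4-benzoquinone; ring B by desymmetrising nitro-Michael addition of quinol 11; C15 by iodination/Stille; C3 by Luche reduction/Mitsunobu.
5. Quinol 11 ⇐ indium allylation with bromide 8 ⇐ PMB-glycolaldehyde + 2-nitropropene (enamine Michael sets C8) + methyl propiolate. Ring order: A → B → ten-membered ring → lactone → epoxide.

Assumption: glycolaldehyde is bought as its PMB ether 3 (PMB is a protecting group, removed in step 13). The nitro-bearing carbon of 4, 7, 8, 10 and 11 is an epimer mixture; it becomes a defined quaternary centre in step 6 and sp2 in step 11.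

Step 1
Reactants: 1 2-nitropropan-1-ol
Product: 2 2-nitroprop-1-ene
Conditions: phthalic anhydride, 150–180 °C, distil under reduced pressure
Reagents that add atoms: none
Why: Dehydration of a β-nitro alcohol through its phthalate half-ester (E1cB) is the standard nitroalkene synthesis and creates no stereocentre.

Step 2
Reactants: 2 2-nitroprop-1-ene; 3 2-[(4-methoxybenzyl)oxy]acetaldehyde
Product: 4 (2R)-2-[(4-methoxybenzyl)oxy]-4-nitropentanal
Conditions: (S)-α,α-diphenylprolinol TMS ether (5 mol %), 3-nitrobenzoic acid (10 mol %), toluene, 0 °C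
Reagents that add atoms: none
Why: Enamine-catalysed Michael addition (Hayashi–Jørgensen catalyst) of the α-alkoxy aldehyde to the unhindered nitroalkene; the (S)-catalyst gives the 2R aldehyde (future C8) with the same facial sense as propanal/nitrostyrene, while the nitro carbon forms as a mixture that does not matter.

Step 3
Reactants: 4 (2R)-2-[(4-methoxybenzyl)oxy]-4-nitropentanal; 5 methyl propiolate
Product: 7 methyl (4R)-3-hydroxy-4-[(4-methoxybenzyl)oxy]-2-methylidene-6-nitroheptanoate, via vinylalane 6 (not isolated)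
Conditions: DIBAL-H, NMO, THF, 0 °C; then 4, 0 → 25 °C
Reagents that add atoms: none
Why: Vinylalumination (a base-free route to Morita–Baylis–Hillman adducts) adds the α-alanyl acrylate to the aldehyde without epimerising the α-alkoxy centre; the new carbinol centre is lost in step 4.

Step 4
Reactants: 7 methyl (4R)-3-hydroxy-4-[(4-methoxybenzyl)oxy]-2-methylidene-6-nitroheptanoate
Product: 8 methyl (2Z,4R)-2-(bromomethyl)-4-[(4-methoxybenzyl)oxy]-6-nitrohept-2-enoate
Conditions: PBr3, Et2O, −10 °C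
Reagents that add atoms: phosphorus tribromide, BrP(Br)Br
Why: SN2′ bromination of the Baylis–Hillman alcohol gives the thermodynamically favoured (Z)-2-(bromomethyl)enoate and leaves C8 untouched.

Step 5
Reactants: 8 methyl (2Z,4R)-2-(bromomethyl)-4-[(4-methoxybenzyl)oxy]-6-nitrohept-2-enoate; 9 1,4-benzoquinone
Product: 11 methyl (3R,4R)-3-(1-hydroxy-4-oxocyclohexa-2,5-dien-1-yl)-4-[(4-methoxybenzyl)oxy]-2-methylidene-6-nitroheptanoate, via allylindium 10 (not isolated)
Conditions: In powder, THF, 25 °C (sonication); then 9, −40 → 0 °C; neutral work-up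
Reagents that add atoms: none
Why: Indium-mediated Barbier-type allylation (SE2′ γ-attack through a six-membered transition state) adds 1,2 to one quinone carbonyl and forms the C6–C7 bond; coordination of indium by the C8 ether oxygen delivers the carbonyl to the C7 face syn to O8 (chelation control) and sets 7R, while C6 is not yet stereogenic.

Step 6
Reactants: 11 methyl (3R,4R)-3-(1-hydroxy-4-oxocyclohexa-2,5-dien-1-yl)-4-[(4-methoxybenzyl)oxy]-2-methylidene-6-nitroheptanoate
Product: 12 methyl 2-[(1R,2R,4S,4aR,8aS)-8a-hydroxy-2-[(4-methoxybenzyl)oxy]-4-methyl-4-nitro-6-oxo-1,2,3,4,4a,5,6,8a-octahydronaphthalen-1-yl]prop-2-enoate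
Conditions: Et3N (0.3 equiv), N,N′-bis[3,5-bis(trifluoromethyl)phenyl]thiourea (0.2 equiv), toluene, 0 → 25 °C
Reagents that add atoms: none
Why: Desymmetrising intramolecular nitro-Michael addition (6-exo-trig) onto the more electrophilic dienone rather than the α-branched acrylate; a chair transition state with C8–OPMB equatorial selects one enone and gives the cis-fused decalin (C1, C6), and the hydrogen-bonded nitronate sits synclinal to the acceptor C=C (Seebach-type topology), so NO2 ends equatorial and the methyl axial at C10.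

Step 7
Reactants: 12 methyl 2-[(1R,2R,4S,4aR,8aS)-8a-hydroxy-2-[(4-methoxybenzyl)oxy]-4-methyl-4-nitro-6-oxo-1,2,3,4,4a,5,6,8a-octahydronaphthalen-1-yl]prop-2-enoate
Product: 13 methyl 2-[(1R,2R,4S,4aR,8aS)-8a-hydroxy-7-iodo-2-[(4-methoxybenzyl)oxy]-4-methyl-4-nitro-6-oxo-1,2,3,4,4a,5,6,8a-octahydronaphthalen-1-yl]prop-2-enoate
Conditions: I2, pyridine–CH2Cl2, 0 → 25 °C
Reagents that add atoms: iodine, II
Why: Johnson α-iodination of the enone (pyridine addition, iodination, elimination); C4 is the only enone α-CH in the molecule and no stereocentre changes.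

Step 8
Reactants: 13 methyl 2-[(1R,2R,4S,4aR,8aS)-8a-hydroxy-7-iodo-2-[(4-methoxybenzyl)oxy]-4-methyl-4-nitro-6-oxo-1,2,3,4,4a,5,6,8a-octahydronaphthalen-1-yl]prop-2-enoate
Product: 14 methyl 2-[(1R,2R,4S,4aR,8aS)-8a-hydroxy-2-[(4-methoxybenzyl)oxy]-4,7-dimethyl-4-nitro-6-oxo-1,2,3,4,4a,5,6,8a-octahydronaphthalen-1-yl]prop-2-enoate
Conditions: Me4Sn, Pd2(dba)3, AsPh3, CuI, DMF, 40 °C
Reagents that add atoms: tetramethyltin, C[Sn](C)(C)C
Why: Stille coupling of the α-iodoenone installs the C15 methyl under neutral conditions; the ring alkene (the future 4Z alkene) is fixed by the six-membered ring.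

Step 9
Reactants: 14 methyl 2-[(1R,2R,4S,4aR,8aS)-8a-hydroxy-2-[(4-methoxybenzyl)oxy]-4,7-dimethyl-4-nitro-6-oxo-1,2,3,4,4a,5,6,8a-octahydronaphthalen-1-yl]prop-2-enoate
Product: 15 methyl 2-[(1R,2R,4S,4aR,6R,8aS)-6,8a-dihydroxy-2-[(4-methoxybenzyl)oxy]-4,7-dimethyl-4-nitro-1,2,3,4,4a,5,6,8a-octahydronaphthalen-1-yl]prop-2-enoate
Conditions: NaBH4, CeCl3·7H2O, MeOH, −78 °C
Reagents that add atoms: none
Why: Luche 1,2-reduction of the enone (acrylate ester and nitro group inert); hydride adds from the convex face opposite ring B, giving the 3R allylic alcohol (OH cis to the C1–C10 bond), which is the epimer needed for inversion.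

Step 10
Reactants: 15 methyl 2-[(1R,2R,4S,4aR,6R,8aS)-6,8a-dihydroxy-2-[(4-methoxybenzyl)oxy]-4,7-dimethyl-4-nitro-1,2,3,4,4a,5,6,8a-octahydronaphthalen-1-yl]prop-2-enoate; 16 (2R)-2-methylbutanoic acid
Product: 17 methyl 2-[(1R,2R,4S,4aR,6S,8aS)-8a-hydroxy-2-[(4-methoxybenzyl)oxy]-4,7-dimethyl-6-{[(2R)-2-methylbutanoyl]oxy}-4-nitro-1,2,3,4,4a,5,6,8a-octahydronaphthalen-1-yl]prop-2-enoate
Conditions: PPh3, DIAD, toluene, 0 °C
Reagents that add atoms: none
Why: Mitsunobu esterification proceeds by SN2 inversion at the secondary allylic carbinol and gives the 3S ester of the target; the tertiary C6 hydroxyl does not react and the acid α-centre is not enolised.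

Step 11
Reactants: 17 methyl 2-[(1R,2R,4S,4aR,6S,8aS)-8a-hydroxy-2-[(4-methoxybenzyl)oxy]-4,7-dimethyl-6-{[(2R)-2-methylbutanoyl]oxy}-4-nitro-1,2,3,4,4a,5,6,8a-octahydronaphthalen-1-yl]prop-2-enoate
Product: 20 methyl 2-[(1R,2R,4E,7S,8Z)-2-[(4-methoxybenzyl)oxy]-4,8-dimethyl-7-{[(2R)-2-methylbutanoyl]oxy}-10-oxocyclodeca-4,8-dien-1-yl]prop-2-enoate, via amine 18 (not isolated), via diazonium acetate 19 (not isolated)
Conditions: Zn dust, AcOH–THF (1:2), 30 °C; filter; t-BuONO (1.2 equiv), 0 °C, 20 min; cold NaHCO3 work-up, use crude at once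
Reagents that add atoms: none
Why: Proposed new method: a denitrative Grob fragmentation in which a tertiary nitro group is the latent leaving group: Zn/AcOH reduces C–NO2 to carbinamine 18, t-BuONO converts it in the same flask into the equatorial alkanediazonium ion 19, and loss of N2 is coupled with cleavage of the antiperiplanar C1–C6 ring-fusion bond under the push of the C6 hydroxyl, so the two six-membered rings open to the ten-membered ketone; the equatorial C1–C2 bond (anti to C10–C9) makes the new 1(10)-alkene E, the ring alkene stays Z, and the weakly acidic medium spares the base-labile C7–H next to the new ketone; the closest known reaction types are the Wharton/Grob fragmentation of 1,3-diol monosulfonates and the nitrous acid deamination–fragmentation of γ-amino alcohols, but a nitro-Michael-derived tertiary nitro group has not been used to trigger a ring-expanding Grob fragmentation.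

Step 12
Reactants: 20 methyl 2-[(1R,2R,4E,7S,8Z)-2-[(4-methoxybenzyl)oxy]-4,8-dimethyl-7-{[(2R)-2-methylbutanoyl]oxy}-10-oxocyclodeca-4,8-dien-1-yl]prop-2-enoate
Product: 22 (3aR,4R,6E,9S,10Z,11aR)-4-[(4-methoxybenzyl)oxy]-6,10-dimethyl-3-methylidene-2-oxo-2,3,3a,4,5,8,9,11a-octahydrocyclodeca[b]furan-9-yl (2R)-2-methylbutanoate, via hydroxy ester 21 (not isolated)
Conditions: NaBH4, CeCl3·7H2O, MeOH, −78 → 0 °C; then PPTS (cat.), CH2Cl2, 25 °C
Reagents that add atoms: none
Why: Luche 1,2-reduction of the ring enone by Felkin–Anh attack anti to the C7–C11 bond on the extended C5–C6–C7–C8 conformer (peripheral attack) gives the 6R alkoxide, which closes the trans-fused α-methylene-γ-lactone on the methyl ester.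

Step 13
Reactants: 22 (3aR,4R,6E,9S,10Z,11aR)-4-[(4-methoxybenzyl)oxy]-6,10-dimethyl-3-methylidene-2-oxo-2,3,3a,4,5,8,9,11a-octahydrocyclodeca[b]furan-9-yl (2R)-2-methylbutanoate
Product: 23 (3aR,4R,6E,9S,10Z,11aR)-4-hydroxy-6,10-dimethyl-3-methylidene-2-oxo-2,3,3a,4,5,8,9,11a-octahydrocyclodeca[b]furan-9-yl (2R)-2-methylbutanoate
Conditions: DDQ, CH2Cl2–pH 7 buffer, 0 °C
Reagents that add atoms: none
Why: Oxidative PMB ether cleavage (benzylic hydride abstraction, hemiacetal hydrolysis) is selective for the electron-rich benzyl ether; esters, lactone and alkenes are left and no stereocentre is touched.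

Step 14
Reactants: 24 angelic acid
Product: 25 (2Z)-2-methylbut-2-en-1-ol
Conditions: LiAlH4, Et2O, 0 °C; Fieser work-up
Reagents that add atoms: none
Why: Hydride reduction of the carboxylic acid to the allylic alcohol without conjugate reduction keeps the Z geometry.

Step 15
Reactants: 25 (2Z)-2-methylbut-2-en-1-ol
Product: 26 [(2S,3R)-2,3-dimethyloxiran-2-yl]methanol
Conditions: Ti(OiPr)4 (cat.), L-(+)-diethyl tartrate (cat.), t-BuOOH, 4 Å MS, CH2Cl2, −20 °C
Reagents that add atoms: tert-butyl hydroperoxide, CC(C)(C)OO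
Why: Sharpless asymmetric epoxidation; L-(+)-tartrate delivers oxygen to the same face as in (E)-hex-2-en-1-ol → (2S,3S), which for this Z-alcohol is the (2S,3R) epoxide with CH2OH and the C3 methyl cis.

Step 16
Reactants: 26 [(2S,3R)-2,3-dimethyloxiran-2-yl]methanol
Product: 27 (2R,3R)-2,3-dimethyloxirane-2-carboxylic acid
Conditions: TEMPO (cat.), PhI(OAc)2, MeCN–H2O, 25 °C
Reagents that add atoms: water, O
Why: Oxoammonium oxidation of the primary alcohol through the aldehyde hydrate to the acid is near-neutral and leaves the epoxide intact; the C2 descriptor changes to R only by CIP priority.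

Step 17
Reactants: 23 (3aR,4R,6E,9S,10Z,11aR)-4-hydroxy-6,10-dimethyl-3-methylidene-2-oxo-2,3,3a,4,5,8,9,11a-octahydrocyclodeca[b]furan-9-yl (2R)-2-methylbutanoate; 27 (2R,3R)-2,3-dimethyloxirane-2-carboxylic acid
Product: 29 (3aR,4R,6E,9S,10Z,11aR)-6,10-dimethyl-9-{[(2R)-2-methylbutanoyl]oxy}-3-methylidene-2-oxo-2,3,3a,4,5,8,9,11a-octahydrocyclodeca[b]furan-4-yl (2R,3R)-2,3-dimethyloxirane-2-carboxylate, via mixed anhydride 28 (not isolated)
Conditions: 27, 2,4,6-trichlorobenzoyl chloride, Et3N, THF, 0 °C; then 23, DMAP, toluene, 25 °C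
Reagents that add atoms: none
Why: Yamaguchi esterification acylates the hindered 8β-hydroxyl with retention at C8 and without opening the epoxy acid.

Step 18
Reactants: 29 (3aR,4R,6E,9S,10Z,11aR)-6,10-dimethyl-9-{[(2R)-2-methylbutanoyl]oxy}-3-methylidene-2-oxo-2,3,3a,4,5,8,9,11a-octahydrocyclodeca[b]furan-4-yl (2R,3R)-2,3-dimethyloxirane-2-carboxylate
Product: 30 CNP0265335.1
Conditions: mCPBA, NaHCO3, CH2Cl2, 0 °C
Reagents that add atoms: meta-chloroperoxybenzoic acid, O=C(OO)c1cccc(Cl)c1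
Why: Prilezhaev epoxidation takes the most electron-rich 1(10)-alkene (the 4,5-alkene is flanked by two allylic acyloxy groups and the exo-methylene is conjugated); attack on the outer face of the E-alkene, which stands perpendicular to the ring, gives the 1β,10α = (1R,10R) trans-epoxide.

**Compound list**
1 | 2-nitropropan-1-ol (racemic) | CC(CO)[N+](=O)[O-] | starting material
2 | 2-nitroprop-1-ene | C=C(C)[N+](=O)[O-] | intermediate
3 | 2-[(4-methoxybenzyl)oxy]acetaldehyde (PMB-protected glycolaldehyde) | O=CCOCc1ccc(OC)cc1 | starting material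
4 | (2R)-2-[(4-methoxybenzyl)oxy]-4-nitropentanal (C4 epimers) | O=C[C@H](OCc1ccc(OC)cc1)CC(C)[N+](=O)[O-] | intermediate
5 | methyl propiolate | C#CC(=O)OC | starting material
6 | [1-(methoxycarbonyl)ethenyl]bis(2-methylpropyl)aluminium (vinylalane) | C=C(C(=O)OC)[Al](CC(C)C)CC(C)C | intermediate (not isolated)
7 | methyl (4R)-3-hydroxy-4-[(4-methoxybenzyl)oxy]-2-methylidene-6-nitroheptanoate (epimers at C3 and C6) | C=C(C(=O)OC)C(O)[C@H](OCc1ccc(OC)cc1)CC(C)[N+](=O)[O-] | intermediate
8 | methyl (2Z,4R)-2-(bromomethyl)-4-[(4-methoxybenzyl)oxy]-6-nitrohept-2-enoate (C6 epimers) | BrC/C(C(=O)OC)=C\[C@H](OCc1ccc(OC)cc1)CC(C)[N+](=O)[O-] | intermediate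
9 | 1,4-benzoquinone | O=C1C=CC(=O)C=C1 | starting material
10 | allylindium reagent from 8 (drawn as the σ-allylindium dibromide) | Br[In](Br)C/C(C(=O)OC)=C\[C@H](OCc1ccc(OC)cc1)CC(C)[N+](=O)[O-] | intermediate (not isolated)
11 | methyl (3R,4R)-3-(1-hydroxy-4-oxocyclohexa-2,5-dien-1-yl)-4-[(4-methoxybenzyl)oxy]-2-methylidene-6-nitroheptanoate (C6 epimers) | C=C(C(=O)OC)[C@@H](C1(O)C=CC(=O)C=C1)[C@H](OCc1ccc(OC)cc1)CC(C)[N+](=O)[O-] | intermediate
12 | methyl 2-[(1R,2R,4S,4aR,8aS)-8a-hydroxy-2-[(4-methoxybenzyl)oxy]-4-methyl-4-nitro-6-oxo-1,2,3,4,4a,5,6,8a-octahydronaphthalen-1-yl]prop-2-enoate (cis-fused) | C=C(C(=O)OC)[C@@H]1[C@H](OCc2ccc(OC)cc2)C[C@](C)([N+](=O)[O-])[C@H]2CC(=O)C=C[C@@]12O | intermediate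
13 | 7-iodo derivative of 12 (same configuration) | C=C(C(=O)OC)[C@@H]1[C@H](OCc2ccc(OC)cc2)C[C@](C)([N+](=O)[O-])[C@H]2CC(=O)C(I)=C[C@@]12O | intermediate
14 | 7-methyl derivative of 12 (same configuration) | C=C(C(=O)OC)[C@@H]1[C@H](OCc2ccc(OC)cc2)C[C@](C)([N+](=O)[O-])[C@H]2CC(=O)C(C)=C[C@@]12O | intermediate
15 | (6R)-allylic alcohol from 14 | C=C(C(=O)OC)[C@@H]1[C@H](OCc2ccc(OC)cc2)C[C@](C)([N+](=O)[O-])[C@H]2C[C@@H](O)C(C)=C[C@@]12O | intermediate
16 | (2R)-2-methylbutanoic acid | CC[C@@H](C)C(=O)O | starting material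
17 | (6S)-(2R)-2-methylbutanoate of the decalin (fragmentation precursor) | C=C(C(=O)OC)[C@@H]1[C@H](OCc2ccc(OC)cc2)C[C@](C)([N+](=O)[O-])[C@H]2C[C@H](OC(=O)[C@H](C)CC)C(C)=C[C@@]12O | intermediate
18 | 4-amino analogue of 17 | C=C(C(=O)OC)[C@@H]1[C@H](OCc2ccc(OC)cc2)C[C@](C)(N)[C@H]2C[C@H](OC(=O)[C@H](C)CC)C(C)=C[C@@]12O | intermediate (not isolated)
19 | 4-diazonium acetate from 18 | C=C(C(=O)OC)[C@@H]1[C@H](OCc2ccc(OC)cc2)C[C@](C)([N+]#N)[C@H]2C[C@H](OC(=O)[C@H](C)CC)C(C)=C[C@@]12O.CC(=O)[O-] | intermediate (not isolated)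
20 | methyl 2-[(1R,2R,4E,7S,8Z)-2-[(4-methoxybenzyl)oxy]-4,8-dimethyl-7-{[(2R)-2-methylbutanoyl]oxy}-10-oxocyclodeca-4,8-dien-1-yl]prop-2-enoate | C=C(C(=O)OC)[C@H]1C(=O)/C=C(/C)[C@@H](OC(=O)[C@H](C)CC)C/C=C(\C)C[C@H]1OCc2ccc(OC)cc2 | intermediate
21 | methyl 2-[(1S,2R,4E,7S,8Z,10R)-10-hydroxy-2-[(4-methoxybenzyl)oxy]-4,8-dimethyl-7-{[(2R)-2-methylbutanoyl]oxy}cyclodeca-4,8-dien-1-yl]prop-2-enoate | C=C(C(=O)OC)[C@H]1[C@H](O)/C=C(/C)[C@@H](OC(=O)[C@H](C)CC)C/C=C(\C)C[C@H]1OCc2ccc(OC)cc2 | intermediate (not isolated)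
22 | (3aR,4R,6E,9S,10Z,11aR)-4-[(4-methoxybenzyl)oxy]-6,10-dimethyl-3-methylidene-2-oxo-2,3,3a,4,5,8,9,11a-octahydrocyclodeca[b]furan-9-yl (2R)-2-methylbutanoate | C=C1C(=O)O[C@@H]2/C=C(/C)[C@@H](OC(=O)[C@H](C)CC)C/C=C(\C)C[C@@H](OCc3ccc(OC)cc3)[C@@H]12 | intermediate
23 | (3aR,4R,6E,9S,10Z,11aR)-4-hydroxy-6,10-dimethyl-3-methylidene-2-oxo-2,3,3a,4,5,8,9,11a-octahydrocyclodeca[b]furan-9-yl (2R)-2-methylbutanoate | C=C1C(=O)O[C@@H]2/C=C(/C)[C@@H](OC(=O)[C@H](C)CC)C/C=C(\C)C[C@@H](O)[C@@H]12 | intermediate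
24 | angelic acid, (2Z)-2-methylbut-2-enoic acid | C/C=C(/C)C(=O)O | starting material
25 | (2Z)-2-methylbut-2-en-1-ol | C/C=C(/C)CO | intermediate
26 | [(2S,3R)-2,3-dimethyloxiran-2-yl]methanol | OC[C@]1(C)O[C@@H]1C | intermediate
27 | (2R,3R)-2,3-dimethyloxirane-2-carboxylic acid | OC(=O)[C@]1(C)O[C@@H]1C | intermediate
28 | (2R,3R)-2,3-dimethyloxirane-2-carboxylic 2,4,6-trichlorobenzoic anhydride | O=C(OC(=O)c1c(Cl)cc(Cl)cc1Cl)[C@]1(C)O[C@@H]1C | intermediate (not isolated)
29 | (3aR,4R,6E,9S,10Z,11aR)-6,10-dimethyl-9-{[(2R)-2-methylbutanoyl]oxy}-3-methylidene-2-oxo-2,3,3a,4,5,8,9,11a-octahydrocyclodeca[b]furan-4-yl (2R,3R)-2,3-dimethyloxirane-2-carboxylate | C=C1C(=O)O[C@@H]2/C=C(/C)[C@@H](OC(=O)[C@H](C)CC)C/C=C(\C)C[C@@H](OC(=O)[C@]3(C)O[C@@H]3C)[C@@H]12 | intermediate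
30 | CNP0265335.1 (1β,10α-epoxide of 29) | C=C1C(=O)O[C@@H]2/C=C(/C)[C@@H](OC(=O)[C@H](C)CC)C[C@H]3O[C@]3(C)C[C@@H](OC(=O)[C@]3(C)O[C@@H]3C)[C@@H]12 | target

**Step count and risks**
Total: 18 steps. Longest linear sequence: 15 steps (steps 1–13, 17, 18); the side chain (steps 14–16) joins in step 17.

The stereochemical outcomes of steps 5, 6, 9, 11 and 12 are predictions from transition-state models and would have to be confirmed by experiment. The three steps most likely to fail:

Step 11 (the proposed new fragmentation). The diazonium ion may eliminate instead of fragmenting, the C6 hydroxyl may lactonise onto the ester before it can push, and the result depends on the equatorial C10–N bond set in step 6. The fallback uses known chemistry with another leaving group: it sets out from 17, which is reduced with Zn/AcOH and the amine 18 is isolated. Exhaustive methylation (MeI, K2CO3, MeOH) gives the trimethylammonium iodide F1. A Hofmann-type Grob fragmentation of this γ-hydroxy ammonium salt (KOt-Bu, 1.0 equiv, THF, −78 °C, cold AcOH quench) expels trimethylamine anti to the C1–C6 bond and comes back to the route at 20.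

Step 5 (indium allylation of benzoquinone). The quinone can be reduced by indium or by the allylmetal, and α-attack or poor 7,8-selectivity is possible. The fallback changes the electrophile to a masked quinone: it sets out from 8 (through 10) and adds to the quinone monoketal 4,4-dimethoxycyclohexa-2,5-dien-1-one F2, made from phenol with PhI(OAc)2 in MeOH. The 1,2-adduct is the quinol ketal F3, and mild hydrolysis (aqueous oxalic acid, THF) comes back to the route at 11.

Step 12 (C6 reduction and lactonisation). Hydride may attack the other face of the flexible ring and give the cis-lactone. The fallback replaces conformational control by hydroxyl-directed reduction: it sets out from 20, whose PMB group is removed first (DDQ) to give the β-hydroxy ketone F4. Me4NBH(OAc)3 (internal hydride delivery, 1,3-anti) then sets 6R relative to the 8-hydroxyl and gives the diol ester F5. Lactonisation through the 6-hydroxyl (PPTS) comes back to the route at 23, so step 13 is no longer needed.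

**Further compounds**
F1 | step 11 | 4-(trimethylammonio) analogue of 18, iodide | C=C(C(=O)OC)[C@@H]1[C@H](OCc2ccc(OC)cc2)C[C@](C)([N+](C)(C)C)[C@H]2C[C@H](OC(=O)[C@H](C)CC)C(C)=C[C@@]12O.[I-]
F2 | step 5 | 4,4-dimethoxycyclohexa-2,5-dien-1-one | COC1(OC)C=CC(=O)C=C1
F3 | step 5 | methyl (3R,4R)-3-(1-hydroxy-4,4-dimethoxycyclohexa-2,5-dien-1-yl)-4-[(4-methoxybenzyl)oxy]-2-methylidene-6-nitroheptanoate | C=C(C(=O)OC)[C@@H](C1(O)C=CC(OC)(OC)C=C1)[C@H](OCc1ccc(OC)cc1)CC(C)[N+](=O)[O-]
F4 | step 12 | methyl 2-[(1R,2R,4E,7S,8Z)-2-hydroxy-4,8-dimethyl-7-{[(2R)-2-methylbutanoyl]oxy}-10-oxocyclodeca-4,8-dien-1-yl]prop-2-enoate | C=C(C(=O)OC)[C@H]1C(=O)/C=C(/C)[C@@H](OC(=O)[C@H](C)CC)C/C=C(\C)C[C@H]1O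
F5 | step 12 | 6,8-diol ester, the PMB-free analogue of 21 | C=C(C(=O)OC)[C@H]1[C@H](O)/C=C(/C)[C@@H](OC(=O)[C@H](C)CC)C/C=C(\C)C[C@H]1O
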